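The numbers of this flask are assumed; no experiment stands behind them.

Reading 0.53 M⁻¹ s⁻¹ against 0.040 M⁻¹ s⁻¹ as a selectivity factor misleads: protic impurity attacks the solid substrate, partner attacks the dissolved substrate, and the two steps do not compete for one species.

solid substrate 10 mM; partner 11.0 mM; protic impurity 5.00 mM; time 8.0 h

    solid substrate + protic impurity → quenched substrate (k1 = 0.53 M⁻¹ s⁻¹)
    dissolved substrate + partner → product (k2 = 0.040 M⁻¹ s⁻¹)
    solid substrate ⇌ dissolved substrate, rate k3*(cs3 - [dissolved substrate]) while solid is left; crystals form when [dissolved substrate] > cs3 (cs3 = 7.9 mM, k3 = 0.0041 s⁻¹)
    partner ⇌ dormant form (K4 = 1.7, k4 = 0.0040 s⁻¹)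

- oak: doubling the dissolution coefficient of step 3, all else as stated
- larch: doubling the solubility in step 3, all else as stated
- elm: doubling the amount of partner, all else as stated

- given per volume of solution although it is solid: solid substrate
- at the start none of the solid substrate is in solution
- run time (flask): 8.0 h

* the product standing at 8.0 h, as a percentage of the solid substrate charged
* the change that raises the amount of product at 8.0 h, in percent of the solid substrate charged most ("none" if none brings more than 2 percentage points) (oak / larch / elm / none)
* amount of product at 8.0 h, in percent of the solid substrate charged, after larch

How does the solid divide? At the start, dissolution into an empty solution outruns quenching by the ratio ρ = 1.22. Reckoned with impurity held at its charge and the solution held empty, dissolution stays constant while quenching falls with the solid. The linear equation for the solid fraction then integrates to the dissolved share, the fraction of the charge that reaches solution, ρ·ln(1+1/ρ) = 73.1%.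

How much partner works? Partner relaxes with a half-life of 1.82 min, shorter than the 0.44 h of dissolved substrate by step 2 at the charged concentrations, so step 4 counts as a pre-equilibrium. It leaves free a fraction 0.370 of the unconsumed partner, and the working constant is 0.0148 M⁻¹ s⁻¹.

Does the dissolved share convert in time? With the dissolved share taken as in solution from the start, my second-order integration over 8.0 h gives 67.2% of product. Doubling ρ lifts the dissolved share to 83.8% and the product to 75.1%. Oak and larch double ρ alike, but as dissolved substrate builds up, the dissolution rate falls per unit of it by 0.0041 s⁻¹ under larch and by 0.00820 s⁻¹ under oak, so I choose larch. In this reckoning elm leaves the dissolved share unchanged, and that share stands below the larch product.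

The forecast starts from the same division, “Solid is split between quenching by impurity and dissolution”. It gives 66%, less than my 67.2%, then larch with 75%.

The flask gives 66.0%, and larch gains most, reaching 74.8%. In the flask, quenched substrate stands at 28.3%, so 71.7% of the charge escaped quenching, against a dissolved share of 73.1%. In the neighbour flask with 20 mM of protic impurity, ρ falls to 0.306 and the dissolved share to 44.4%. That flask holds 56.8% quenched substrate, leaving 43.2% unquenched, and 41.6% product.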